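Ring C is cut at O1–C2 and C4–C4a. Both bonds form in one pot from an aryl ester in which the ring A oxygen destined to be O1 carries an enantiopure 2-aryl glycidic acid: bromine–lithium exchange at the future C4a triggers an anionic ortho-Fries shift (C4–C4a), and the phenoxide thus unmasked opens the oxirane at its CH2 terminus (O1–C2), releasing the C3 carbinol. The step exploits the ortho placement of O1 and the C4 acyl carbon on ring A and the 1,2-relationship of C2 to the C3 oxygen. The sacrificial O1–acyl bond, absent from the target, fixes the 8-prenyl regiochemistry; C3 (S) stems from a Sharpless epoxidation.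

Key step: step 12

Assumption: C3 of the target is S as drawn; tert-butyl (2-methylbut-3-en-2-yl) carbonate is taken as a purchasable reagent.
Abbreviations: MOM = methoxymethyl; prenyl = 3-methylbut-2-en-1-yl; ArB = 2-methoxy-4-(methoxymethoxy)-3-prenylphenyl.

Step 1
Reactants: 1 4-chloro-3-methoxyphenol
Product: 2 1-chloro-2-methoxy-4-(methoxymethoxy)benzene
Conditions: MOMCl, i-Pr2NEt, CH2Cl2, 0 °C to rt
Reagents that add atoms: chloromethyl methyl ether (COCCl)
Why: O-alkylation of the phenol (Williamson-type acetal formation) installs the MOM group, which directs the next lithiation and is stable to organolithium reagents.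

Step 2
Reactants: 2 1-chloro-2-methoxy-4-(methoxymethoxy)benzene
Product: 4 1-chloro-2-methoxy-4-(methoxymethoxy)-3-prenylbenzene, via aryllithium 3 (not isolated)
Conditions: n-BuLi, TMEDA, THF, −40 °C; then CuI (10 mol %), prenyl bromide, −78 °C to rt
Reagents that add atoms: 1-bromo-3-methylbut-2-ene (CC(C)=CCBr)
Why: Directed ortho metalation removes the proton flanked by OMOM and OMe (the aryl chloride does not exchange with n-BuLi at this temperature), and copper-catalysed SN2 allylation of the aryllithium should give the linear prenyl group.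

Step 3
Reactants: 4 1-chloro-2-methoxy-4-(methoxymethoxy)-3-prenylbenzene
Product: 6 2-ArB-prop-2-en-1-ol, via arylboronate 5 (not isolated)
Conditions: Pd(OAc)2, XPhos, B2pin2, KOAc, 1,4-dioxane, 100 °C; then 2-bromoprop-2-en-1-ol, aq K3PO4, 80 °C
Reagents that add atoms: 2-bromoprop-2-en-1-ol (C=C(Br)CO)
Why: Miyaura borylation of the electron-rich aryl chloride, followed in the same pot by Suzuki–Miyaura coupling with the vinyl bromide, builds the C1'–C3 bond while the trisubstituted prenyl alkene stays out of the reaction.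

Step 4
Reactants: 6 2-ArB-prop-2-en-1-ol
Product: 7 [(2R)-2-ArB-oxiran-2-yl]methanol
Conditions: Ti(OiPr)4 (10 mol %), D-(−)-diisopropyl tartrate (12 mol %), t-BuOOH, 4 Å MS, CH2Cl2, −25 °C, non-acidic work-up
Reagents that add atoms: tert-butyl hydroperoxide (CC(C)(C)OO)
Why: Sharpless asymmetric epoxidation: the Ti(OiPr)4–tartrate catalyst binds the allylic alcohol, so only the allylic 1,1-disubstituted alkene is epoxidised (prenyl untouched), and by the facial rule for allylic alcohols the D-(−)-tartrate should give the R epoxy alcohol, which becomes C3 (S) of the target.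

Step 5
Reactants: 7 [(2R)-2-ArB-oxiran-2-yl]methanol
Product: 9 (2S)-2-ArB-oxirane-2-carboxylic acid, via epoxy aldehyde 8 (not isolated)
Conditions: TEMPO (20 mol %), PhI(OAc)2, MeCN/pH 7 phosphate buffer, 0 °C to rt
Reagents that add atoms: water (O)
Why: Oxoammonium (TEMPO) oxidation takes the primary alcohol to aldehyde 8, whose hydrate is oxidised on to the acid under near-neutral conditions that spare the epoxide, the MOM ethers and the prenyl group; the stereocentre is untouched and its descriptor changes from R to S only through the priority rules.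

Step 6
Reactants: 10 5-methoxybenzene-1,3-diol
Product: 11 1-methoxy-3,5-bis(methoxymethoxy)benzene
Conditions: MOMCl, i-Pr2NEt, CH2Cl2, 0 °C to rt
Reagents that add atoms: chloromethyl methyl ether (COCCl)
Why: Double O-alkylation gives the bis-acetal whose two OMOM groups jointly direct the next lithiation.

Step 7
Reactants: 11 1-methoxy-3,5-bis(methoxymethoxy)benzene
Product: 13 2-bromo-5-methoxy-1,3-bis(methoxymethoxy)benzene, via aryllithium 12 (not isolated)
Conditions: n-BuLi, THF, 0 °C; then BrCCl2CCl2Br, −78 °C to rt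
Reagents that add atoms: 1,2-dibromo-1,1,2,2-tetrachloroethane (BrC(Cl)(Cl)C(Cl)(Cl)Br)
Why: Directed ortho metalation occurs at the carbon flanked by both OMOM groups (the future C4a), and electrophilic bromination of the aryllithium places the halogen there and nowhere else.

Step 8
Reactants: 13 2-bromo-5-methoxy-1,3-bis(methoxymethoxy)benzene
Product: 14 2-bromo-5-methoxy-3-(methoxymethoxy)phenol
Conditions: HCl (1 equiv), MeOH/THF, 0 °C, stopped after loss of one acetal
Reagents that add atoms: none
Why: Acid-catalysed acetal methanolysis of one of two equivalent MOM groups gives the monophenol as the first-formed product, to be separated from recovered 13 and over-cleaved diol, both of which can be recycled.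

Step 9
Reactants: 14 2-bromo-5-methoxy-3-(methoxymethoxy)phenol
Product: 15 2-bromo-5-methoxy-1-(methoxymethoxy)-3-[(2-methylbut-3-en-2-yl)oxy]benzene
Conditions: tert-butyl (2-methylbut-3-en-2-yl) carbonate, Pd(PPh3)4 (2 mol %), THF, 0 °C
Reagents that add atoms: tert-butyl (2-methylbut-3-en-2-yl) carbonate (CC(C)(C)OC(=O)OC(C)(C)C=C)
Why: Tsuji–Trost O-allylation: Pd(PPh3)4 ionises the tertiary carbonate and the phenoxide attacks the substituted terminus of the 1,1-dimethylallyl intermediate under kinetic control at 0 °C, while the electron-rich, doubly flanked aryl bromide should not undergo oxidative addition under these conditions.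

Step 10
Reactants: 15 2-bromo-5-methoxy-1-(methoxymethoxy)-3-[(2-methylbut-3-en-2-yl)oxy]benzene
Product: 17 2-bromo-5-methoxy-3-(methoxymethoxy)-6-prenylphenol, via dienone 16 (not isolated)
Conditions: N,N-diethylaniline, 130 °C
Reagents that add atoms: none
Why: Aromatic Claisen rearrangement: the [3,3] shift can end productively only at the free ortho carbon between the ether oxygen and OMe (the other ortho carbon bears Br), so dienone 16 tautomerises to the phenol with a linear prenyl group at the future C8 and a free hydroxyl at the future O1.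

Step 11
Reactants: 9 (2S)-2-ArB-oxirane-2-carboxylic acid; 17 2-bromo-5-methoxy-3-(methoxymethoxy)-6-prenylphenol
Product: 19 2-bromo-5-methoxy-3-(methoxymethoxy)-6-prenylphenyl (2S)-2-ArB-oxirane-2-carboxylate, via acyl fluoride 18 (not isolated)
Conditions: cyanuric fluoride, pyridine, CH2Cl2, −20 to 0 °C; then 17, DMAP, i-Pr2NEt, 40 °C
Reagents that add atoms: none
Why: Acyl fluoride esterification: the small, non-enolisable acyl fluoride 18 forms under conditions that spare the oxirane and should acylate the di-ortho-substituted phenol under DMAP catalysis without touching the C3 stereocentre.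

Step 12
Reactants: 19 2-bromo-5-methoxy-3-(methoxymethoxy)-6-prenylphenyl (2S)-2-ArB-oxirane-2-carboxylate
Product: 22 (3S)-3-hydroxy-7-methoxy-5-(methoxymethoxy)-3-ArB-8-prenyl-2,3-dihydro-4H-chromen-4-one, via aryllithium 20 (not isolated), via lithium phenoxide epoxy ketone 21 (not isolated)
Conditions: t-BuLi (2.1 equiv), THF/Et2O, −100 °C; then DMPU, −100 °C to rt; aq NH4Cl
Reagents that add atoms: none
Why: Bromine–lithium exchange at the carbon between the two ring A oxygens gives aryllithium 20, which adds to the neighbouring ester carbonyl and collapses with 1,3-O-to-C acyl migration (anionic ortho-Fries shift), creating C4–C4a and unmasking the O1 phenoxide 21; on warming with DMPU this phenoxide attacks the oxirane CH2 (C2) in an SN2 opening that creates O1–C2 and liberates the C3 alkoxide. The closest known reactions are the halogen–metal-exchange-induced anionic Fries rearrangement of ortho-bromophenyl esters and the base-mediated cyclisation of 2'-hydroxyaryl α,β-epoxy ketones to 3-hydroxychromanones (Algar–Flynn–Oyamada-type closure). Ring C closes by 6-endo-tet opening of the epoxide at its unsubstituted terminus, since the 5-exo alternative would require substitution at the fully substituted benzylic C3. No new stereocentre is formed: none of the four bonds at C3 is broken, so the S configuration installed in step 4 is carried over unchanged. The step needs site-selective C-acylation and a single mode of ring closure: the bromine fixes the metalation site, the ester tether delivers the acyl group only to that ortho carbon and frees only the oxygen next to the prenyl group while the other oxygen stays a MOM ether, which secures the 8-prenyl (not 6-prenyl) chromanone, and the doubly ortho-substituted ketone resists a second organolithium addition.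

Step 13
Reactants: 22 (3S)-3-hydroxy-7-methoxy-5-(methoxymethoxy)-3-ArB-8-prenyl-2,3-dihydro-4H-chromen-4-one
Product: 23 sophonorol F
Conditions: ZnBr2, n-PrSH, CH2Cl2, 0 °C
Reagents that add atoms: none
Why: Lewis acid-promoted acetal cleavage with thiol capture of the methoxymethyl cation should remove both aryl MOM ethers under conditions mild enough for the tertiary benzylic α-ketol and the two prenyl groups.

Compound list
1 | 4-chloro-3-methoxyphenol | COc1cc(O)ccc1Cl | starting material
2 | 1-chloro-2-methoxy-4-(methoxymethoxy)benzene | COCOc1ccc(Cl)c(OC)c1 | intermediate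
3 | [3-chloro-2-methoxy-6-(methoxymethoxy)phenyl]lithium | COCOc1ccc(Cl)c(OC)c1[Li] | intermediate
4 | 1-chloro-2-methoxy-4-(methoxymethoxy)-3-(3-methylbut-2-en-1-yl)benzene | COCOc1ccc(Cl)c(OC)c1CC=C(C)C | intermediate
5 | 2-[2-methoxy-4-(methoxymethoxy)-3-(3-methylbut-2-en-1-yl)phenyl]-4,4,5,5-tetramethyl-1,3,2-dioxaborolane | COCOc1ccc(B2OC(C)(C)C(C)(C)O2)c(OC)c1CC=C(C)C | intermediate
6 | 2-[2-methoxy-4-(methoxymethoxy)-3-(3-methylbut-2-en-1-yl)phenyl]prop-2-en-1-ol | C=C(CO)c1ccc(OCOC)c(CC=C(C)C)c1OC | intermediate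
7 | [(2R)-2-[2-methoxy-4-(methoxymethoxy)-3-(3-methylbut-2-en-1-yl)phenyl]oxiran-2-yl]methanol | OC[C@@]2(CO2)c1ccc(OCOC)c(CC=C(C)C)c1OC | intermediate
8 | (2S)-2-[2-methoxy-4-(methoxymethoxy)-3-(3-methylbut-2-en-1-yl)phenyl]oxirane-2-carbaldehyde | O=C[C@@]2(CO2)c1ccc(OCOC)c(CC=C(C)C)c1OC | intermediate
9 | (2S)-2-[2-methoxy-4-(methoxymethoxy)-3-(3-methylbut-2-en-1-yl)phenyl]oxirane-2-carboxylic acid | OC(=O)[C@@]2(CO2)c1ccc(OCOC)c(CC=C(C)C)c1OC | intermediate
10 | 5-methoxybenzene-1,3-diol | COc1cc(O)cc(O)c1 | starting material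
11 | 1-methoxy-3,5-bis(methoxymethoxy)benzene | COCOc1cc(OC)cc(OCOC)c1 | intermediate
12 | [4-methoxy-2,6-bis(methoxymethoxy)phenyl]lithium | COCOc1cc(OC)cc(OCOC)c1[Li] | intermediate
13 | 2-bromo-5-methoxy-1,3-bis(methoxymethoxy)benzene | COCOc1cc(OC)cc(OCOC)c1Br | intermediate
14 | 2-bromo-5-methoxy-3-(methoxymethoxy)phenol | COCOc1cc(OC)cc(O)c1Br | intermediate
15 | 2-bromo-5-methoxy-1-(methoxymethoxy)-3-[(2-methylbut-3-en-2-yl)oxy]benzene | COCOc1cc(OC)cc(OC(C)(C)C=C)c1Br | intermediate
16 | 2-bromo-5-methoxy-3-(methoxymethoxy)-6-(3-methylbut-2-en-1-yl)cyclohexa-2,4-dien-1-one | O=C1C(Br)=C(OCOC)C=C(OC)C1CC=C(C)C | intermediate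
17 | 2-bromo-5-methoxy-3-(methoxymethoxy)-6-(3-methylbut-2-en-1-yl)phenol | Oc1c(Br)c(OCOC)cc(OC)c1CC=C(C)C | intermediate
18 | (2S)-2-[2-methoxy-4-(methoxymethoxy)-3-(3-methylbut-2-en-1-yl)phenyl]oxirane-2-carbonyl fluoride | O=C(F)[C@@]2(CO2)c1ccc(OCOC)c(CC=C(C)C)c1OC | intermediate
19 | 2-bromo-5-methoxy-3-(methoxymethoxy)-6-(3-methylbut-2-en-1-yl)phenyl (2S)-2-[2-methoxy-4-(methoxymethoxy)-3-(3-methylbut-2-en-1-yl)phenyl]oxirane-2-carboxylate | O=C(Oc1c(Br)c(OCOC)cc(OC)c1CC=C(C)C)[C@@]2(CO2)c3ccc(OCOC)c(CC=C(C)C)c3OC | intermediate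
20 | [2-({(2S)-2-[2-methoxy-4-(methoxymethoxy)-3-(3-methylbut-2-en-1-yl)phenyl]oxiran-2-yl}carbonyloxy)-4-methoxy-6-(methoxymethoxy)-3-(3-methylbut-2-en-1-yl)phenyl]lithium | O=C(Oc1c([Li])c(OCOC)cc(OC)c1CC=C(C)C)[C@@]2(CO2)c3ccc(OCOC)c(CC=C(C)C)c3OC | intermediate
21 | lithium 2-{[(2S)-2-[2-methoxy-4-(methoxymethoxy)-3-(3-methylbut-2-en-1-yl)phenyl]oxiran-2-yl]carbonyl}-5-methoxy-3-(methoxymethoxy)-6-(3-methylbut-2-en-1-yl)phenolate | [Li]Oc1c(CC=C(C)C)c(OC)cc(OCOC)c1C(=O)[C@@]2(CO2)c3ccc(OCOC)c(CC=C(C)C)c3OC | intermediate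
22 | (3S)-3-hydroxy-7-methoxy-5-(methoxymethoxy)-3-[2-methoxy-4-(methoxymethoxy)-3-(3-methylbut-2-en-1-yl)phenyl]-8-(3-methylbut-2-en-1-yl)-2,3-dihydro-4H-chromen-4-one | COc1cc(OCOC)c2c(c1CC=C(C)C)OC[C@@](O)(c1ccc(OCOC)c(CC=C(C)C)c1OC)C2=O | intermediate
23 | sophonorol F, (3S)-3,5-dihydroxy-3-[4-hydroxy-2-methoxy-3-(3-methylbut-2-en-1-yl)phenyl]-7-methoxy-8-(3-methylbut-2-en-1-yl)-2,3-dihydro-4H-chromen-4-one | COc1cc(O)c2c(c1CC=C(C)C)OC[C@@](O)(c1ccc(O)c(CC=C(C)C)c1OC)C2=O | target

Total steps: 13 (steps 1–5 build the ring B/C3 acid, steps 6–10 the ring A phenol, steps 11–13 join, cyclise and deprotect). Longest linear sequence: 8 steps (10 → 23; 1 → 23 is equally long).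

Steps most likely to fail

1. Step 12. Addition of t-BuLi to the aryl ester carbonyl, or direct attack of the aryllithium on the oxirane, may outrun the acyl shift. Closure of the phenoxide onto the oxirane may also stall, or the product alkoxide may undergo α-ketol rearrangement. The fallback sets out from 9 and 17 and rejoins the route at 22, forming O1–C2 first and C4–C4a second. Acid 9 is methylated (TMSCHN2, MeOH/toluene) to methyl (2S)-2-ArB-oxirane-2-carboxylate F1. Phenol 17 with Cs2CO3 in DMF at 60 °C then opens the oxirane of F1 at its CH2 terminus to give methyl (2S)-3-[2-bromo-5-methoxy-3-(methoxymethoxy)-6-prenylphenoxy]-2-hydroxy-2-ArB-propanoate F2. After masking the tertiary hydroxyl as its sodium alkoxide (NaH), bromine–lithium exchange with t-BuLi at −100 °C and Parham cyclisation onto the methyl ester close ring C and give 22.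

2. Step 4. Opening or rearrangement of the very electron-rich tertiary benzylic oxirane promoted by Ti(OiPr)4 during reaction or work-up, and erosion of facial selectivity, are the concerns. The fallback sets out from 6 and rejoins at 9 through 8, so that the oxirane always sits next to a carbonyl group. Alcohol 6 is oxidised with MnO2 in CH2Cl2 to 2-ArB-prop-2-enal F3. Iminium-catalysed nucleophilic epoxidation (α,α-diphenylprolinol trimethylsilyl ether, aqueous H2O2, CH2Cl2) gives epoxy aldehyde 8; the catalyst antipode is chosen to deliver the S epoxide, and the sense is checked by reducing a sample to 7. Pinnick oxidation (NaClO2, NaH2PO4, 2-methylbut-2-ene, t-BuOH/water) then gives 9.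

3. Step 11. Acylation of the di-ortho-substituted phenol by the α-quaternary acyl fluoride may be slow enough that fluoride or pyridine opens the oxirane instead. The fallback sets out from 6 and 17 and rejoins at 22; it joins the fragments before the stereocentre exists and installs the C3 hydroxyl last.
   - Alcohol 6 is oxidised (TEMPO, PhI(OAc)2, MeCN/water, via the enal F3) to 2-ArB-prop-2-enoic acid F4, which oxalyl chloride with catalytic DMF converts to 2-ArB-prop-2-enoyl chloride F5.
   - Phenol 17 with NaH in THF at 50 °C is acylated by F5 to 2-bromo-5-methoxy-3-(methoxymethoxy)-6-prenylphenyl 2-ArB-prop-2-enoate F6.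
   - t-BuLi at −100 °C (bromine–lithium exchange, anionic Fries shift), then aq NH4Cl, gives 1-[2-hydroxy-4-methoxy-6-(methoxymethoxy)-3-prenylphenyl]-2-ArB-prop-2-en-1-one F7.
   - NaOAc in EtOH closes F7 by 6-endo-trig oxa-Michael addition to racemic 7-methoxy-5-(methoxymethoxy)-3-ArB-8-prenyl-2,3-dihydro-4H-chromen-4-one F8.
   - Enolisation of F8 (NaHMDS, THF, −78 °C) and hydroxylation with the appropriate antipode of (8,8-dichlorocamphorylsulfonyl)oxaziridine sets C3 under reagent control and gives 22.

Further compounds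
F1 | step 12 | methyl (2S)-2-[2-methoxy-4-(methoxymethoxy)-3-(3-methylbut-2-en-1-yl)phenyl]oxirane-2-carboxylate | COC(=O)[C@@]2(CO2)c1ccc(OCOC)c(CC=C(C)C)c1OC
F2 | step 12 | methyl (2S)-3-[2-bromo-5-methoxy-3-(methoxymethoxy)-6-(3-methylbut-2-en-1-yl)phenoxy]-2-hydroxy-2-[2-methoxy-4-(methoxymethoxy)-3-(3-methylbut-2-en-1-yl)phenyl]propanoate | COC(=O)[C@@](O)(COc1c(Br)c(OCOC)cc(OC)c1CC=C(C)C)c2ccc(OCOC)c(CC=C(C)C)c2OC
F3 | step 4 | 2-[2-methoxy-4-(methoxymethoxy)-3-(3-methylbut-2-en-1-yl)phenyl]prop-2-enal | C=C(C=O)c1ccc(OCOC)c(CC=C(C)C)c1OC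
F4 | step 11 | 2-[2-methoxy-4-(methoxymethoxy)-3-(3-methylbut-2-en-1-yl)phenyl]prop-2-enoic acid | C=C(C(=O)O)c1ccc(OCOC)c(CC=C(C)C)c1OC
F5 | step 11 | 2-[2-methoxy-4-(methoxymethoxy)-3-(3-methylbut-2-en-1-yl)phenyl]prop-2-enoyl chloride | C=C(C(=O)Cl)c1ccc(OCOC)c(CC=C(C)C)c1OC
F6 | step 11 | 2-bromo-5-methoxy-3-(methoxymethoxy)-6-(3-methylbut-2-en-1-yl)phenyl 2-[2-methoxy-4-(methoxymethoxy)-3-(3-methylbut-2-en-1-yl)phenyl]prop-2-enoate | C=C(C(=O)Oc1c(Br)c(OCOC)cc(OC)c1CC=C(C)C)c2ccc(OCOC)c(CC=C(C)C)c2OC
F7 | step 11 | 1-[2-hydroxy-4-methoxy-6-(methoxymethoxy)-3-(3-methylbut-2-en-1-yl)phenyl]-2-[2-methoxy-4-(methoxymethoxy)-3-(3-methylbut-2-en-1-yl)phenyl]prop-2-en-1-one | C=C(C(=O)c1c(O)c(CC=C(C)C)c(OC)cc1OCOC)c2ccc(OCOC)c(CC=C(C)C)c2OC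
F8 | step 11 | racemic 7-methoxy-5-(methoxymethoxy)-3-[2-methoxy-4-(methoxymethoxy)-3-(3-methylbut-2-en-1-yl)phenyl]-8-(3-methylbut-2-en-1-yl)-2,3-dihydro-4H-chromen-4-one | COc1cc(OCOC)c2c(c1CC=C(C)C)OCC(c1ccc(OCOC)c(CC=C(C)C)c1OC)C2=O
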